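**Retrosynthetic overview**
1. The only ring, the 42-membered lactone, is closed late (step 40) by an intramolecular Stille coupling at C3–C4, after esterifying O41; the 4Z-iodoalkene comes from a Wittig iodo-olefination of a C5 aldehyde.
2. The chain is cut at C21–C22 (acetylide + epoxide) and C37–C38 (acetylide + tosylate); one Lindlar reduction turns both alkynes into the Z-alkenes.
3. Both methyl/hydroxyl pairs (C18/C19 and C42/C43) come from one [2,3]-Wittig rearrangement of the (Z)-allyl propargyl ether made from (R)-but-3-yn-2-ol (1,3-chirality transfer), giving the common alcohol 8.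
4. C7–C17: three (S)-epichlorohydrin units joined by silyl-dithiane linchpins; C9, C13, C17 are set by hydroxyl-directed anti reduction. C23–C31: three (R)-epoxides joined the same way, dithianes then removed reductively.
5. C41 is set by chelation-controlled ketone reduction and C49 is bought in (R)-propylene oxide.

Assumption and conventions: carbons carry target numbering C1 (lactone C=O) to C50; C4′ is the extra vinyl CH2 lost in step 35; "dithiane at Cn" means that carbon is C2 of a 1,3-dithiane; TBS = tert-butyldimethylsilyl, TES = triethylsilyl, PMB = 4-methoxybenzyl, Ts = 4-toluenesulfonyl; all centres are as in the target (7S,9R,11S,13R,15S,17R,18R,19R,23R,27R,31R,41S,42S,43R,49R) and as written in the SMILES; (R)-but-3-yn-2-ol, both epichlorohydrins, (R)-benzyl glycidyl ether and (R)-propylene oxide are taken as catalogue items; the reagent solution 16 of step 7 is not stored, and its preparation is repeated on the scale needed directly before each of steps 8, 9, 17 and 18.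

Step 1
Reactants: 1 (R)-but-3-yn-2-ol
Product: 3 (R)-pent-3-yn-2-ol, via dilithio alkynoxide 2 (not isolated)
Conditions: n-BuLi (2.1 equiv), THF, −78 → −20 °C; MeI (1.0 equiv), −78 °C → rt; H2O
Reagents that add atoms: iodomethane CI
Why: SN2 methylation of the alkoxide–acetylide dianion occurs at the acetylide carbon, its more nucleophilic site, and does not involve the bought carbinol centre.

Step 2
Reactants: 3 (R)-pent-3-yn-2-ol
Product: 4 (R,Z)-pent-3-en-2-ol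
Conditions: H2 (1 atm), Pd/CaCO3 poisoned with Pb(OAc)2 (Lindlar catalyst), quinoline, pentane, rt
Reagents that add atoms: none
Why: Lindlar semi-hydrogenation adds H2 syn to the alkyne and stops at the (Z)-alkene, leaving the carbinol centre untouched.

Step 3
Reactants: 4 (R,Z)-pent-3-en-2-ol; 5 3-bromo-1-(trimethylsilyl)prop-1-yne
Product: 6 (R,Z)-trimethyl[3-(pent-3-en-2-yloxy)prop-1-yn-1-yl]silane
Conditions: NaH, THF, 0 °C; then 5, Bu4NI (cat.), 0 °C → rt
Reagents that add atoms: none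
Why: Williamson etherification of the sodium alkoxide with the reactive propargylic bromide forms only the O–CH2 bond, so the carbinol configuration and the Z geometry are kept.

Step 4
Reactants: 6 (R,Z)-trimethyl[3-(pent-3-en-2-yloxy)prop-1-yn-1-yl]silane
Product: 8 (3S,4R,E)-4-methyl-1-(trimethylsilyl)hept-5-en-1-yn-3-ol, via lithiated ether 7 (not isolated)
Conditions: n-BuLi, THF, −78 °C; H2O
Reagents that add atoms: none
Why: [2,3]-Wittig sigmatropic rearrangement through a five-membered envelope: the carbinol methyl sits pseudo-equatorial to avoid 1,3-allylic strain with the Z-methyl, the alkynyl group is exo, so the new C–C bond forms suprafacially with complete 1,3-chirality transfer, giving the (E)-alkene and the syn methyl/hydroxyl pair (C18/C19 and later C42/C43).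

Step 5
Reactants: 8 (3S,4R,E)-4-methyl-1-(trimethylsilyl)hept-5-en-1-yn-3-ol
Product: 10 (3S,4S)-4-(1,3-dithian-2-yl)-1-(trimethylsilyl)pent-1-yn-3-ol, via hydroxy aldehyde 9 (not isolated)
Conditions: O3, CH2Cl2, −78 °C; PPh3, −78 °C → rt; concentrate; then HS(CH2)3SH, BF3·OEt2 (cat.), CH2Cl2, −40 °C
Reagents that add atoms: propane-1,3-dithiol SCCCS
Why: Ozonolysis cleaves the alkene much faster than the silyl alkyne, and immediate Lewis-acid dithioacetalisation traps the labile β-hydroxy aldehyde as the Corey–Seebach acyl-anion precursor without touching C18.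

Step 6
Reactants: 11 (S)-epichlorohydrin; 12 vinylmagnesium bromide
Product: 14 (S)-2-allyloxirane, via chlorohydrin 13 (not isolated)
Conditions: CuI (10 mol%), THF, −40 °C; then aq. NaOH, Et2O, rt
Reagents that add atoms: none
Why: Cu-catalysed Grignard opening at the epoxide CH2 followed by base-induced chlorohydrin closure never touches the stereocentre, so C7 is the bought epichlorohydrin centre.

Step 7
Reactants: 15 2-(tert-butyldimethylsilyl)-1,3-dithiane
Product: 16 2-lithio-2-(tert-butyldimethylsilyl)-1,3-dithiane (cold ethereal solution, used at once)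
Conditions: t-BuLi (1.05 equiv), Et2O, −78 → −45 °C, 1 h
Reagents that add atoms: tert-butyllithium [Li]C(C)(C)C
Why: Metalation of the C2–H, acidified by two sulfur atoms and silicon, gives the silyl dithiane anion (Corey–Seebach acyl-anion equivalent) cleanly; no stereocentre is involved.

Step 8
Reactants: 16 2-lithio-2-(tert-butyldimethylsilyl)-1,3-dithiane; 14 (S)-2-allyloxirane; 11 (S)-epichlorohydrin
Product: 19 C4′–C12 epoxide (7-OTBS; dithiane at C9; 11,12-epoxide), via alkoxide adduct 17 (not isolated), via chloroalkoxide 18 (not isolated)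
Conditions: 14 added to 16, Et2O, −78 → −25 °C; then 11, HMPA, −78 °C → rt
Reagents that add atoms: none
Why: Three-component linchpin coupling: the dithiane anion opens 14 at CH2, HMPA triggers the 1,4-Brook silyl shift, and the new anion opens epichlorohydrin at its epoxide CH2 before the alkoxide displaces chloride, so C7 and C11 are both bought centres.

Step 9
Reactants: 16 2-lithio-2-(tert-butyldimethylsilyl)-1,3-dithiane; 19 C4′–C12 epoxide; 11 (S)-epichlorohydrin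
Product: 22 C4′–C16 epoxide (7,11-bis-OTBS; dithianes at C9 and C13; 15,16-epoxide), via alkoxide adduct 20 (not isolated), via chloroalkoxide 21 (not isolated)
Conditions: 19 added to 16, Et2O, −78 → −25 °C; then 11, HMPA, −78 °C → rt
Reagents that add atoms: none
Why: Second linchpin coupling of the same kind (epoxide opening, Brook rearrangement, epichlorohydrin opening and closure) installs C13 as a masked ketone and C15 as a bought centre.

Step 10
Reactants: 10 (3S,4S)-4-(1,3-dithian-2-yl)-1-(trimethylsilyl)pent-1-yn-3-ol; 22 C4′–C16 epoxide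
Product: 24 C4′–C21 tris-dithiane (7,11-bis-OTBS; 15,19-diol; 21-TMS), via dilithio dithiane 23 (not isolated)
Conditions: 10, n-BuLi then t-BuLi, THF/HMPA (10:1), −78 °C; 22, −78 → −20 °C; H2O
Reagents that add atoms: none
Why: Corey–Seebach alkylation: the C19 alkoxide protects the propargylic C–H so that t-BuLi lithiates the dithiane carbon, and this acyl-anion equivalent opens the terminal epoxide at CH2 to form C16–C17.

Step 11
Reactants: 24 C4′–C21 tris-dithiane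
Product: 25 C4′–C21 tetrol tris-dithiane (terminal alkyne)
Conditions: Bu4NF, THF, 0 °C → rt
Reagents that add atoms: none
Why: Fluoride cleaves both silyl ethers and the alkynyl C–Si bond while no base-sensitive β-hydroxy ketone is yet present.

Step 12
Reactants: 25 C4′–C21 tetrol tris-dithiane
Product: 26 C4′–C21 9,13,17-trione 7,11,15,19-tetrol
Conditions: MeI, CaCO3, MeCN/H2O (9:1), 45 °C
Reagents that add atoms: water O
Why: Alkylative dithiane hydrolysis (S-methylation then buffered hydrolysis) is neutral, so the alkene, the alkyne and the epimerisable C18 next to the new ketone survive.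

Step 13
Reactants: 26 C4′–C21 9,13,17-trione 7,11,15,19-tetrol
Product: 27 C4′–C21 7,9,11,13,15,17,19-heptol
Conditions: Me4NBH(OAc)3, MeCN/AcOH (1:1), −40 → −20 °C
Reagents that add atoms: none
Why: Evans–Saksena reduction delivers hydride intramolecularly from a β-alkoxyborohydride to give 1,3-anti diols; each ketone is flanked by two hydroxyls that demand the same face, so C9, C13 and C17 are set anti to their neighbours.

Step 14
Reactants: 27 C4′–C21 heptol
Product: 28 7,9,11,13,15,19-hexa-TES ether of 27 (17-OH free)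
Conditions: Et3SiCl (6.3 equiv), imidazole, CH2Cl2/DMF, −20 → 0 °C
Reagents that add atoms: chlorotriethylsilane CC[Si](CC)(CC)Cl
Why: Imidazole-promoted silylation with the silyl chloride takes the six carbinols flanked by CH2 groups or by the slim alkyne, while the C17 hydroxyl, crowded by the C18 methine and the new C15 and C19 silyl ethers, lags; any heptakis-ether formed is simply the product of step 15.

Step 15
Reactants: 28 hexa-TES ether of 27
Product: 29 hepta-TES ether of 27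
Conditions: Et3SiOTf (1.5 equiv), 2,6-lutidine, CH2Cl2, −78 → 0 °C
Reagents that add atoms: triethylsilyl trifluoromethanesulfonate CC[Si](CC)(CC)OS(=O)(=O)C(F)(F)F
Why: The far more electrophilic silyl triflate caps the hindered C17 hydroxyl and leaves the alkyne C–H free.

Step 16
Reactants: 30 (R)-epichlorohydrin; 31 benzyl 5-bromopentyl ether
Product: 34 (R)-2-[6-(benzyloxy)hexyl]oxirane, via Grignard reagent 32 (not isolated), via chlorohydrin 33 (not isolated)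
Conditions: 31, Mg, THF; CuI (10 mol%), 30, −40 °C; then aq. NaOH, rt
Reagents that add atoms: none
Why: Cu-catalysed Grignard opening at the epoxide CH2 and chlorohydrin closure leave the bought centre (C31) untouched.

Step 17
Reactants: 16 2-lithio-2-(tert-butyldimethylsilyl)-1,3-dithiane; 34 (R)-2-[6-(benzyloxy)hexyl]oxirane; 30 (R)-epichlorohydrin
Product: 37 C26–C37 epoxide (26,27-epoxide; dithiane at C29; 31-OTBS; 37-OBn), via alkoxide adduct 35 (not isolated), via chloroalkoxide 36 (not isolated)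
Conditions: 34 added to 16, Et2O, −78 → −25 °C; then 30, HMPA, −78 °C → rt
Reagents that add atoms: none
Why: Linchpin coupling (epoxide opening, 1,4-Brook rearrangement, epichlorohydrin opening and closure) joins two bought centres (C31, C27) through the one-carbon unit C29.

Step 18
Reactants: 16 2-lithio-2-(tert-butyldimethylsilyl)-1,3-dithiane; 37 C26–C37 epoxide; 38 (R)-benzyl glycidyl ether
Product: 40 C22–C37 bis-dithiane (22-OBn; 23-OH; dithianes at C25 and C29; 27,31-bis-OTBS; 37-OBn), via alkoxide adduct 39 (not isolated)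
Conditions: 37 added to 16, Et2O, −78 → −25 °C; then 38, HMPA, −78 → 0 °C; H2O
Reagents that add atoms: none
Why: Second linchpin coupling; the Brook-generated anion opens the glycidyl ether at CH2, so C23 is also a bought centre and is left as the only free hydroxyl.

Step 19
Reactants: 40 C22–C37 bis-dithiane
Product: 41 C22–C37 22,23,37-triol (27,31-bis-OTBS)
Conditions: Raney Ni (W-2), H2 (1 atm), EtOH, reflux
Reagents that add atoms: none
Why: Raney Ni hydrogenolysis turns both dithiane carbons into CH2 and cleaves both benzyl ethers in one operation, while the silyl ethers are inert.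

Step 20
Reactants: 41 C22–C37 triol
Product: 43 C22–C37 epoxy tosylate (22,23-epoxide; 27,31-bis-OTBS; 37-OTs), via bis-tosylate 42 (not isolated)
Conditions: TsCl (2.2 equiv), Et3N, Bu2SnO (5 mol%), CH2Cl2, 0 °C → rt; then K2CO3, MeOH, 0 °C
Reagents that add atoms: 4-toluenesulfonyl chloride Cc1ccc(cc1)S(Cl)(=O)=O
Why: Stannylene-assisted sulfonylation takes the two primary hydroxyls, then intramolecular Williamson closure of the 1,2-hydroxy tosylate gives the terminal epoxide without touching C23, leaving the remote tosylate as the later alkylation handle.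

Step 21
Reactants: 44 (R)-propylene oxide; 12 vinylmagnesium bromide
Product: 45 (R)-pent-4-en-2-ol
Conditions: CuI (10 mol%), THF, −40 °C; H2O
Reagents that add atoms: none
Why: Cu-catalysed Grignard opening at the epoxide CH2 keeps the bought centre (C49).

Step 22
Reactants: 45 (R)-pent-4-en-2-ol
Product: 46 (R)-tert-butyldimethyl(pent-4-en-2-yloxy)silane
Conditions: TBSCl, imidazole, DMF, rt
Reagents that add atoms: tert-butyldimethylsilyl chloride CC(C)(C)[Si](C)(C)Cl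
Why: Standard imidazole-promoted silylation of the secondary alcohol.

Step 23
Reactants: 46 (R)-tert-butyldimethyl(pent-4-en-2-yloxy)silane
Product: 48 (R)-tert-butyl[(5-iodopentan-2-yl)oxy]dimethylsilane, via alkylzirconocene chloride 47 (not isolated)
Conditions: Cp2Zr(H)Cl, CH2Cl2, rt; then I2, 0 °C
Reagents that add atoms: iodine II
Why: Hydrozirconation puts Zr on the terminal carbon (anti-Markovnikov) and iodinolysis of the C–Zr bond gives the primary iodide.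

Step 24
Reactants: 8 (3S,4R,E)-4-methyl-1-(trimethylsilyl)hept-5-en-1-yn-3-ol
Product: 49 (3S,4R,E)-4-methylhept-5-en-1-yn-3-ol
Conditions: K2CO3, MeOH, rt
Reagents that add atoms: none
Why: Methanolysis of the alkynyl C–Si bond frees the terminal alkyne for chain extension.

Step 25
Reactants: 49 (3S,4R,E)-4-methylhept-5-en-1-yn-3-ol; 48 (R)-tert-butyl[(5-iodopentan-2-yl)oxy]dimethylsilane
Product: 51 C41–C50 alkynol (prop-1-enyl as masked C41; 43-OH; C44≡C45; 49-OTBS), via dilithio alkynol 50 (not isolated)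
Conditions: n-BuLi (2.1 equiv), THF/HMPA, −78 → 0 °C; 48, 0 °C → rt; H2O
Reagents that add atoms: none
Why: SN2 alkylation of the alkoxide–acetylide dianion occurs at carbon (the softer, more nucleophilic site) and forms C45–C46.

Step 26
Reactants: 51 C41–C50 alkynol
Product: 52 43-O-PMB ether of 51
Conditions: NaH, 4-methoxybenzyl chloride, Bu4NI (cat.), THF/DMF, 0 °C → rt
Reagents that add atoms: 4-methoxybenzyl chloride COc1ccc(CCl)cc1
Why: Williamson etherification installs the PMB ether that will act as the chelating group at C43.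

Step 27
Reactants: 52 43-O-PMB ether of 51
Product: 53 C41 aldehyde (42-Me; 43-OPMB; C44≡C45; 49-OTBS)
Conditions: OsO4 (2 mol%), NaIO4, 2,6-lutidine, dioxane/H2O (3:1), rt
Reagents that add atoms: osmium tetroxide O=[Os](=O)(=O)=O; sodium periodate [Na+].[O-]I(=O)(=O)=O
Why: Johnson–Lemieux oxidation: OsO4 dihydroxylates the alkene far faster than the alkyne and periodate cleaves the diol, with lutidine suppressing over-oxidation and epimerisation at C42.

Step 28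
Reactants: 53 C41 aldehyde
Product: 54 saturated C41 aldehyde (42-Me; 43-OPMB; 49-OTBS)
Conditions: H2 (1 atm), Pd/C, pyridine (0.5 equiv), EtOAc, rt
Reagents that add atoms: none
Why: Heterogeneous hydrogenation saturates the alkyne, and pyridine-moderated Pd/C leaves the PMB ether and the aliphatic aldehyde intact.

Step 29
Reactants: 54 saturated C41 aldehyde; 55 propargyl bromide
Product: 57 C38–C50 homopropargylic alcohols (C41 epimers), via allenylzinc bromide 56 (not isolated)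
Conditions: Zn, THF, 0 °C → rt; H2O
Reagents that add atoms: none
Why: Barbier propargylation through the allenylzinc (SE2′) gives the homopropargylic alcohol; the C41 ratio is irrelevant because the carbinol is oxidised next.

Step 30
Reactants: 57 C38–C50 homopropargylic alcohols
Product: 58 C38–C50 β,γ-ynone (C41 ketone)
Conditions: Dess–Martin periodinane, NaHCO3, CH2Cl2, 0 °C
Reagents that add atoms: none
Why: Buffered Dess–Martin oxidation gives the β,γ-alkynyl ketone without base-induced isomerisation to the allenone or epimerisation at C42.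

Step 31
Reactants: 58 C38–C50 β,γ-ynone
Product: 59 C38–C50 alkynol (41-OH; 42-Me; 43-OPMB; 49-OTBS)
Conditions: Zn(BH4)2, Et2O, −40 °C
Reagents that add atoms: none
Why: Chelation-controlled (Cram-chelate) reduction: Zn bridges the ketone and the β-OPMB oxygen, the C42 methyl and C44 chain sit on the same face of the chelate, and hydride attacks the opposite face to give the all-syn C41–C43 triad.

Step 32
Reactants: 29 hepta-TES ether of 27; 43 C22–C37 epoxy tosylate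
Product: 61 C4′–C37 alkynol (C20≡C21; 23-OH; 27,31-bis-OTBS; 37-OTs), via lithium acetylide 60 (not isolated)
Conditions: 29, n-BuLi, THF, −78 °C; BF3·OEt2; 43, −78 °C; H2O
Reagents that add atoms: none
Why: Yamaguchi–Hirao alkynylation: the BF3-activated epoxide is opened at CH2 by the lithium acetylide, the tosylate is inert at −78 °C, and C23 stays as bought.

Step 33
Reactants: 61 C4′–C37 alkynol
Product: 62 23-O-TBS ether of 61
Conditions: TBSOTf, 2,6-lutidine, CH2Cl2, −78 °C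
Reagents that add atoms: tert-butyldimethylsilyl trifluoromethanesulfonate CC(C)(C)[Si](C)(C)OS(=O)(=O)C(F)(F)F
Why: Silyl triflate protection of the only free hydroxyl so that O41 will later be the single acylation site.

Step 34
Reactants: 59 C38–C50 alkynol; 62 23-O-TBS ether of 61
Product: 64 C4′–C50 diyne (C20≡C21; C38≡C39; 41-OH), via dilithio alkynol 63 (not isolated)
Conditions: 59 (2 equiv), n-BuLi (4 equiv), THF/HMPA (5:1), −78 → 0 °C; 62, 0 °C → rt; H2O
Reagents that add atoms: none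
Why: SN2 alkylation of the acetylide (the lithium alkoxide is far less nucleophilic) by the primary tosylate forms C37–C38.

Step 35
Reactants: 64 C4′–C50 diyne
Product: 65 C5 aldehyde diyne
Conditions: OsO4 (5 mol%), NaIO4, 2,6-lutidine, dioxane/H2O (3:1), rt
Reagents that add atoms: osmium tetroxide O=[Os](=O)(=O)=O; sodium periodate [Na+].[O-]I(=O)(=O)=O
Why: Johnson–Lemieux cleavage of the only C=C bond (internal alkynes react much more slowly with OsO4) unveils the C5 aldehyde after all organolithium steps are done.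

Step 36
Reactants: 65 C5 aldehyde diyne
Product: 66 (20Z,38Z)-C5 aldehyde
Conditions: H2 (1 atm), Pd/CaCO3 poisoned with Pb(OAc)2 (Lindlar catalyst), quinoline, EtOAc, rt
Reagents that add atoms: none
Why: Lindlar semi-hydrogenation adds H2 syn to both alkynes to give the two (Z)-alkenes, while the aldehyde, PMB and silyl ethers are untouched.

Step 37
Reactants: 66 (20Z,38Z)-C5 aldehyde; 67 ethyltriphenylphosphonium bromide
Product: 71 (4Z,20Z,38Z)-C4 vinyl iodide (41-OH), via phosphorus ylide 68 (not isolated), via iodoethylphosphonium iodide 69 (not isolated), via iodo ylide 70 (not isolated)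
Conditions: 67 (3 equiv), n-BuLi, THF, rt; I2, −78 °C; NaN(SiMe3)2, −20 °C; 66, −78 → −20 °C
Reagents that add atoms: iodine II
Why: Zhao modification of the Wittig reaction: the α-iodo ylide gives the (Z)-2-iodoalkene with iodine cis to C6, which fixes the later 4Z geometry.

Step 38
Reactants: 72 (E)-1,2-bis(tributylstannyl)ethene
Product: 74 (E)-3-(tributylstannyl)acrylic acid, via vinyllithium 73 (not isolated)
Conditions: n-BuLi, THF, −78 °C; CO2; dil. HCl
Reagents that add atoms: carbon dioxide O=C=O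
Why: Tin–lithium exchange with retention of alkene geometry followed by carboxylation.

Step 39
Reactants: 71 (4Z,20Z,38Z)-C4 vinyl iodide; 74 (E)-3-(tributylstannyl)acrylic acid
Product: 75 41-O-[(E)-3-(tributylstannyl)acryloyl] ester of 71
Conditions: DCC, DMAP, CH2Cl2, 0 °C → rt
Reagents that add atoms: none
Why: Steglich esterification of the only free hydroxyl (O41), with retention at C41.

Step 40
Reactants: 75 41-O-[(E)-3-(tributylstannyl)acryloyl] ester of 71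
Product: 76 protected macrolactone (hepta-TES; tetra-TBS; 43-OPMB)
Conditions: Pd2(dba)3 (10 mol%), AsPh3 (40 mol%), i-Pr2NEt, DMF/THF (1:1), 1 mM, rt
Reagents that add atoms: none
Why: Intramolecular Stille coupling at high dilution forms C3–C4 and the 42-membered ring with retention of both alkene geometries, giving the (2E,4Z)-dienoate.

Step 41
Reactants: 76 protected macrolactone
Product: 77 43-hydroxy macrolactone (hepta-TES; tetra-TBS)
Conditions: DDQ, CH2Cl2/pH 7 buffer (10:1), 0 °C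
Reagents that add atoms: none
Why: Oxidative PMB cleavage (benzylic hydride abstraction, hydrolysis of the oxocarbenium ion) frees O43 without touching silyl ethers, the dienoate or the Z-alkenes.

Step 42
Reactants: 77 43-hydroxy macrolactone
Product: 78 CNP0071908.1
Conditions: HF·pyridine, pyridine, THF, 0 °C → rt
Reagents that add atoms: none
Why: Buffered fluoride-mediated global desilylation removes the seven TES and four TBS ethers under mildly acidic conditions that avoid acyl migration and lactone opening.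

**Compound list**
1 | (R)-but-3-yn-2-ol | C[C@@H](O)C#C | starting material
2 | dilithio derivative of 1 (lithium alkoxide, lithium acetylide) | C[C@@H](O[Li])C#C[Li] | intermediate
3 | (R)-pent-3-yn-2-ol | C[C@@H](O)C#CC | intermediate
4 | (R,Z)-pent-3-en-2-ol | C[C@@H](O)/C=C\C | intermediate
5 | 3-bromo-1-(trimethylsilyl)prop-1-yne | BrCC#C[Si](C)(C)C | starting material
6 | (R,Z)-trimethyl[3-(pent-3-en-2-yloxy)prop-1-yn-1-yl]silane | C[C@@H](OCC#C[Si](C)(C)C)/C=C\C | intermediate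
7 | α-lithiated propargylic ether of 6 | C[C@@H](OC([Li])C#C[Si](C)(C)C)/C=C\C | intermediate
8 | (3S,4R,E)-4-methyl-1-(trimethylsilyl)hept-5-en-1-yn-3-ol | C/C=C/[C@@H](C)[C@H](O)C#C[Si](C)(C)C | intermediate
9 | (2S,3S)-3-hydroxy-2-methyl-5-(trimethylsilyl)pent-4-ynal | O=C[C@@H](C)[C@H](O)C#C[Si](C)(C)C | intermediate
10 | (3S,4S)-4-(1,3-dithian-2-yl)-1-(trimethylsilyl)pent-1-yn-3-ol | C1CSC(SC1)[C@@H](C)[C@H](O)C#C[Si](C)(C)C | intermediate
11 | (S)-epichlorohydrin | ClC[C@@H]1CO1 | starting material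
12 | vinylmagnesium bromide | C=C[Mg]Br | starting material
13 | (S)-1-chloropent-4-en-2-ol | ClC[C@@H](O)CC=C | intermediate
14 | (S)-2-allyloxirane | C=CC[C@H]1CO1 | intermediate
15 | 2-(tert-butyldimethylsilyl)-1,3-dithiane | C1CSC(SC1)[Si](C)(C)C(C)(C)C | starting material
16 | 2-lithio-2-(tert-butyldimethylsilyl)-1,3-dithiane | [Li]C1(SCCCS1)[Si](C)(C)C(C)(C)C | intermediate
17 | lithium alkoxide adduct of 16 and 14 (C7–OLi, silyl dithiane at C9) | C=CC[C@H](O[Li])CC1(SCCCS1)[Si](C)(C)C(C)(C)C | intermediate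
18 | lithium chloroalkoxide (7-OTBS, dithiane at C9, C11–OLi, C12–Cl) | C=CC[C@H](O[Si](C)(C)C(C)(C)C)CC1(SCCCS1)C[C@H](O[Li])CCl | intermediate
19 | C4′–C12 epoxide (7-OTBS, dithiane at C9, (S)-11,12-epoxide) | C=CC[C@H](O[Si](C)(C)C(C)(C)C)CC1(SCCCS1)C[C@H]2CO2 | intermediate
20 | lithium alkoxide adduct of 16 and 19 (C11–OLi, silyl dithiane at C13) | C=CC[C@H](O[Si](C)(C)C(C)(C)C)CC1(SCCCS1)C[C@H](O[Li])CC2(SCCCS2)[Si](C)(C)C(C)(C)C | intermediate
21 | lithium chloroalkoxide (7,11-bis-OTBS, dithianes at C9 and C13, C15–OLi, C16–Cl) | C=CC[C@H](O[Si](C)(C)C(C)(C)C)CC1(SCCCS1)C[C@H](O[Si](C)(C)C(C)(C)C)CC2(SCCCS2)C[C@H](O[Li])CCl | intermediate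
22 | C4′–C16 epoxide (7,11-bis-OTBS, dithianes at C9 and C13, (S)-15,16-epoxide) | C=CC[C@H](O[Si](C)(C)C(C)(C)C)CC1(SCCCS1)C[C@H](O[Si](C)(C)C(C)(C)C)CC2(SCCCS2)C[C@H]3CO3 | intermediate
23 | dilithio derivative of 10 (C17 carbanion, C19 alkoxide) | [Li]C1(SCCCS1)[C@@H](C)[C@H](O[Li])C#C[Si](C)(C)C | intermediate
24 | C4′–C21 tris-dithiane (7,11-bis-OTBS, 15,19-diol, dithianes at C9, C13, C17, 21-TMS) | C=CC[C@H](O[Si](C)(C)C(C)(C)C)CC1(SCCCS1)C[C@H](O[Si](C)(C)C(C)(C)C)CC2(SCCCS2)C[C@H](O)CC3(SCCCS3)[C@@H](C)[C@H](O)C#C[Si](C)(C)C | intermediate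
25 | C4′–C21 tetrol tris-dithiane (7,11,15,19-tetrol, terminal alkyne) | C=CC[C@H](O)CC1(SCCCS1)C[C@H](O)CC2(SCCCS2)C[C@H](O)CC3(SCCCS3)[C@@H](C)[C@H](O)C#C | intermediate
26 | C4′–C21 9,13,17-trione 7,11,15,19-tetrol | C=CC[C@H](O)CC(=O)C[C@H](O)CC(=O)C[C@H](O)CC(=O)[C@@H](C)[C@H](O)C#C | intermediate
27 | C4′–C21 7,9,11,13,15,17,19-heptol (18-methyl, C20≡C21–H) | C=CC[C@H](O)C[C@@H](O)C[C@H](O)C[C@@H](O)C[C@H](O)C[C@@H](O)[C@@H](C)[C@H](O)C#C | intermediate
28 | 7,9,11,13,15,19-hexa-TES ether of 27 (17-OH free) | C=CC[C@H](O[Si](CC)(CC)CC)C[C@@H](O[Si](CC)(CC)CC)C[C@H](O[Si](CC)(CC)CC)C[C@@H](O[Si](CC)(CC)CC)C[C@H](O[Si](CC)(CC)CC)C[C@@H](O)[C@@H](C)[C@H](O[Si](CC)(CC)CC)C#C | intermediate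
29 | hepta-TES ether of 27 | C=CC[C@H](O[Si](CC)(CC)CC)C[C@@H](O[Si](CC)(CC)CC)C[C@H](O[Si](CC)(CC)CC)C[C@@H](O[Si](CC)(CC)CC)C[C@H](O[Si](CC)(CC)CC)C[C@@H](O[Si](CC)(CC)CC)[C@@H](C)[C@H](O[Si](CC)(CC)CC)C#C | intermediate
30 | (R)-epichlorohydrin | ClC[C@H]1CO1 | starting material
31 | benzyl 5-bromopentyl ether | BrCCCCCOCc1ccccc1 | starting material
32 | [5-(benzyloxy)pentyl]magnesium bromide | Br[Mg]CCCCCOCc1ccccc1 | intermediate
33 | (R)-8-(benzyloxy)-1-chlorooctan-2-ol | ClC[C@H](O)CCCCCCOCc1ccccc1 | intermediate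
34 | (R)-2-[6-(benzyloxy)hexyl]oxirane | C1[C@H](O1)CCCCCCOCc2ccccc2 | intermediate
35 | lithium alkoxide adduct of 16 and 34 (C31–OLi, silyl dithiane at C29) | CC(C)(C)[Si](C)(C)C1(SCCCS1)C[C@H](O[Li])CCCCCCOCc2ccccc2 | intermediate
36 | lithium chloroalkoxide (C26–Cl, C27–OLi, dithiane at C29, 31-OTBS, 37-OBn) | ClC[C@H](O[Li])CC1(SCCCS1)C[C@H](O[Si](C)(C)C(C)(C)C)CCCCCCOCc2ccccc2 | intermediate
37 | C26–C37 epoxide ((R)-26,27-epoxide, dithiane at C29, 31-OTBS, 37-OBn) | C1[C@H](O1)CC2(SCCCS2)C[C@H](O[Si](C)(C)C(C)(C)C)CCCCCCOCc3ccccc3 | intermediate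
38 | (R)-benzyl glycidyl ether | c1ccccc1COC[C@H]2CO2 | starting material
39 | lithium alkoxide adduct of 16 and 37 (C27–OLi, silyl dithiane at C25) | CC(C)(C)[Si](C)(C)C1(SCCCS1)C[C@H](O[Li])CC2(SCCCS2)C[C@H](O[Si](C)(C)C(C)(C)C)CCCCCCOCc3ccccc3 | intermediate
40 | C22–C37 bis-dithiane (22-OBn, 23-OH, dithianes at C25 and C29, 27,31-bis-OTBS, 37-OBn) | c1ccccc1COC[C@H](O)CC2(SCCCS2)C[C@H](O[Si](C)(C)C(C)(C)C)CC3(SCCCS3)C[C@H](O[Si](C)(C)C(C)(C)C)CCCCCCOCc4ccccc4 | intermediate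
41 | C22–C37 22,23,37-triol (27,31-bis-OTBS) | OC[C@H](O)CCC[C@H](O[Si](C)(C)C(C)(C)C)CCC[C@H](O[Si](C)(C)C(C)(C)C)CCCCCCO | intermediate
42 | 22,37-bis-tosylate of 41 | Cc1ccc(cc1)S(=O)(=O)OC[C@H](O)CCC[C@H](O[Si](C)(C)C(C)(C)C)CCC[C@H](O[Si](C)(C)C(C)(C)C)CCCCCCOS(=O)(=O)c2ccc(C)cc2 | intermediate
43 | C22–C37 epoxy tosylate ((R)-22,23-epoxide, 27,31-bis-OTBS, 37-OTs) | C1[C@H](O1)CCC[C@H](O[Si](C)(C)C(C)(C)C)CCC[C@H](O[Si](C)(C)C(C)(C)C)CCCCCCOS(=O)(=O)c2ccc(C)cc2 | intermediate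
44 | (R)-propylene oxide | C[C@@H]1CO1 | starting material
45 | (R)-pent-4-en-2-ol | C=CC[C@@H](C)O | intermediate
46 | (R)-tert-butyldimethyl(pent-4-en-2-yloxy)silane | C=CC[C@@H](C)O[Si](C)(C)C(C)(C)C | intermediate
47 | alkylzirconocene chloride from 46 | Cl[Zr](C1C=CC=C1)(C2C=CC=C2)CCC[C@@H](C)O[Si](C)(C)C(C)(C)C | intermediate
48 | (R)-tert-butyl[(5-iodopentan-2-yl)oxy]dimethylsilane | ICCC[C@@H](C)O[Si](C)(C)C(C)(C)C | intermediate
49 | (3S,4R,E)-4-methylhept-5-en-1-yn-3-ol | C/C=C/[C@@H](C)[C@H](O)C#C | intermediate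
50 | dilithio derivative of 49 | C/C=C/[C@@H](C)[C@H](O[Li])C#C[Li] | intermediate
51 | C41–C50 alkynol ((E)-prop-1-enyl on C42 as masked C41, 43-OH, C44≡C45, 49-OTBS) | C/C=C/[C@@H](C)[C@H](O)C#CCCC[C@@H](C)O[Si](C)(C)C(C)(C)C | intermediate
52 | 43-O-PMB ether of 51 | C/C=C/[C@@H](C)[C@H](OCc1ccc(OC)cc1)C#CCCC[C@@H](C)O[Si](C)(C)C(C)(C)C | intermediate
53 | C41 aldehyde (42-Me, 43-OPMB, C44≡C45, 49-OTBS) | O=C[C@@H](C)[C@H](OCc1ccc(OC)cc1)C#CCCC[C@@H](C)O[Si](C)(C)C(C)(C)C | intermediate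
54 | saturated C41 aldehyde (42-Me, 43-OPMB, 49-OTBS) | O=C[C@@H](C)[C@H](OCc1ccc(OC)cc1)CCCCC[C@@H](C)O[Si](C)(C)C(C)(C)C | intermediate
55 | propargyl bromide | BrCC#C | starting material
56 | allenylzinc bromide | Br[Zn]C=C=C | intermediate
57 | C38–C50 homopropargylic alcohols (C41 epimers) | C#CCC(O)[C@@H](C)[C@H](OCc1ccc(OC)cc1)CCCCC[C@@H](C)O[Si](C)(C)C(C)(C)C | intermediate
58 | C38–C50 β,γ-ynone (C41 ketone) | C#CCC(=O)[C@@H](C)[C@H](OCc1ccc(OC)cc1)CCCCC[C@@H](C)O[Si](C)(C)C(C)(C)C | intermediate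
59 | C38–C50 alkynol (41-OH, 42-Me, 43-OPMB, 49-OTBS) | C#CC[C@H](O)[C@@H](C)[C@H](OCc1ccc(OC)cc1)CCCCC[C@@H](C)O[Si](C)(C)C(C)(C)C | intermediate
60 | lithium acetylide of 29 | C=CC[C@H](O[Si](CC)(CC)CC)C[C@@H](O[Si](CC)(CC)CC)C[C@H](O[Si](CC)(CC)CC)C[C@@H](O[Si](CC)(CC)CC)C[C@H](O[Si](CC)(CC)CC)C[C@@H](O[Si](CC)(CC)CC)[C@@H](C)[C@H](O[Si](CC)(CC)CC)C#C[Li] | intermediate
61 | C4′–C37 alkynol (hepta-TES, C20≡C21, 23-OH, 27,31-bis-OTBS, 37-OTs) | C=CC[C@H](O[Si](CC)(CC)CC)C[C@@H](O[Si](CC)(CC)CC)C[C@H](O[Si](CC)(CC)CC)C[C@@H](O[Si](CC)(CC)CC)C[C@H](O[Si](CC)(CC)CC)C[C@@H](O[Si](CC)(CC)CC)[C@@H](C)[C@H](O[Si](CC)(CC)CC)C#CC[C@H](O)CCC[C@H](O[Si](C)(C)C(C)(C)C)CCC[C@H](O[Si](C)(C)C(C)(C)C)CCCCCCOS(=O)(=O)c1ccc(C)cc1 | intermediate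
62 | 23-O-TBS ether of 61 | C=CC[C@H](O[Si](CC)(CC)CC)C[C@@H](O[Si](CC)(CC)CC)C[C@H](O[Si](CC)(CC)CC)C[C@@H](O[Si](CC)(CC)CC)C[C@H](O[Si](CC)(CC)CC)C[C@@H](O[Si](CC)(CC)CC)[C@@H](C)[C@H](O[Si](CC)(CC)CC)C#CC[C@H](O[Si](C)(C)C(C)(C)C)CCC[C@H](O[Si](C)(C)C(C)(C)C)CCC[C@H](O[Si](C)(C)C(C)(C)C)CCCCCCOS(=O)(=O)c1ccc(C)cc1 | intermediate
63 | dilithio derivative of 59 | [Li]C#CC[C@H](O[Li])[C@@H](C)[C@H](OCc1ccc(OC)cc1)CCCCC[C@@H](C)O[Si](C)(C)C(C)(C)C | intermediate
64 | C4′–C50 diyne (C20≡C21, C38≡C39, 41-OH, hepta-TES, tetra-TBS, 43-OPMB) | C=CC[C@H](O[Si](CC)(CC)CC)C[C@@H](O[Si](CC)(CC)CC)C[C@H](O[Si](CC)(CC)CC)C[C@@H](O[Si](CC)(CC)CC)C[C@H](O[Si](CC)(CC)CC)C[C@@H](O[Si](CC)(CC)CC)[C@@H](C)[C@H](O[Si](CC)(CC)CC)C#CC[C@H](O[Si](C)(C)C(C)(C)C)CCC[C@H](O[Si](C)(C)C(C)(C)C)CCC[C@H](O[Si](C)(C)C(C)(C)C)CCCCCCC#CC[C@H](O)[C@@H](C)[C@H](OCc1ccc(OC)cc1)CCCCC[C@@H](C)O[Si](C)(C)C(C)(C)C | intermediate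
65 | C5 aldehyde diyne | O=CC[C@H](O[Si](CC)(CC)CC)C[C@@H](O[Si](CC)(CC)CC)C[C@H](O[Si](CC)(CC)CC)C[C@@H](O[Si](CC)(CC)CC)C[C@H](O[Si](CC)(CC)CC)C[C@@H](O[Si](CC)(CC)CC)[C@@H](C)[C@H](O[Si](CC)(CC)CC)C#CC[C@H](O[Si](C)(C)C(C)(C)C)CCC[C@H](O[Si](C)(C)C(C)(C)C)CCC[C@H](O[Si](C)(C)C(C)(C)C)CCCCCCC#CC[C@H](O)[C@@H](C)[C@H](OCc1ccc(OC)cc1)CCCCC[C@@H](C)O[Si](C)(C)C(C)(C)C | intermediate
66 | (20Z,38Z)-C5 aldehyde | O=CC[C@H](O[Si](CC)(CC)CC)C[C@@H](O[Si](CC)(CC)CC)C[C@H](O[Si](CC)(CC)CC)C[C@@H](O[Si](CC)(CC)CC)C[C@H](O[Si](CC)(CC)CC)C[C@@H](O[Si](CC)(CC)CC)[C@@H](C)[C@H](O[Si](CC)(CC)CC)/C=C\C[C@H](O[Si](C)(C)C(C)(C)C)CCC[C@H](O[Si](C)(C)C(C)(C)C)CCC[C@H](O[Si](C)(C)C(C)(C)C)CCCCCC/C=C\C[C@H](O)[C@@H](C)[C@H](OCc1ccc(OC)cc1)CCCCC[C@@H](C)O[Si](C)(C)C(C)(C)C | intermediate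
67 | ethyltriphenylphosphonium bromide | CC[P+](c1ccccc1)(c1ccccc1)c1ccccc1.[Br-] | starting material
68 | ethylidenetriphenylphosphorane | CC=P(c1ccccc1)(c1ccccc1)c1ccccc1 | intermediate
69 | (1-iodoethyl)triphenylphosphonium iodide | CC(I)[P+](c1ccccc1)(c1ccccc1)c1ccccc1.[I-] | intermediate
70 | (1-iodoethylidene)triphenylphosphorane | CC(I)=P(c1ccccc1)(c1ccccc1)c1ccccc1 | intermediate
71 | (4Z,20Z,38Z)-C4 vinyl iodide (41-OH) | C/C(I)=C/C[C@H](O[Si](CC)(CC)CC)C[C@@H](O[Si](CC)(CC)CC)C[C@H](O[Si](CC)(CC)CC)C[C@@H](O[Si](CC)(CC)CC)C[C@H](O[Si](CC)(CC)CC)C[C@@H](O[Si](CC)(CC)CC)[C@@H](C)[C@H](O[Si](CC)(CC)CC)/C=C\C[C@H](O[Si](C)(C)C(C)(C)C)CCC[C@H](O[Si](C)(C)C(C)(C)C)CCC[C@H](O[Si](C)(C)C(C)(C)C)CCCCCC/C=C\C[C@H](O)[C@@H](C)[C@H](OCc1ccc(OC)cc1)CCCCC[C@@H](C)O[Si](C)(C)C(C)(C)C | intermediate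
72 | (E)-1,2-bis(tributylstannyl)ethene | CCCC[Sn](CCCC)(CCCC)/C=C/[Sn](CCCC)(CCCC)CCCC | starting material
73 | (E)-[2-(tributylstannyl)vinyl]lithium | [Li]/C=C/[Sn](CCCC)(CCCC)CCCC | intermediate
74 | (E)-3-(tributylstannyl)acrylic acid | OC(=O)/C=C/[Sn](CCCC)(CCCC)CCCC | intermediate
75 | 41-O-[(E)-3-(tributylstannyl)acryloyl] ester of 71 | C/C(I)=C/C[C@H](O[Si](CC)(CC)CC)C[C@@H](O[Si](CC)(CC)CC)C[C@H](O[Si](CC)(CC)CC)C[C@@H](O[Si](CC)(CC)CC)C[C@H](O[Si](CC)(CC)CC)C[C@@H](O[Si](CC)(CC)CC)[C@@H](C)[C@H](O[Si](CC)(CC)CC)/C=C\C[C@H](O[Si](C)(C)C(C)(C)C)CCC[C@H](O[Si](C)(C)C(C)(C)C)CCC[C@H](O[Si](C)(C)C(C)(C)C)CCCCCC/C=C\C[C@H](OC(=O)/C=C/[Sn](CCCC)(CCCC)CCCC)[C@@H](C)[C@H](OCc1ccc(OC)cc1)CCCCC[C@@H](C)O[Si](C)(C)C(C)(C)C | intermediate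
76 | protected macrolactone (hepta-TES, tetra-TBS, 43-OPMB) | CC1=C/C[C@H](O[Si](CC)(CC)CC)C[C@@H](O[Si](CC)(CC)CC)C[C@H](O[Si](CC)(CC)CC)C[C@@H](O[Si](CC)(CC)CC)C[C@H](O[Si](CC)(CC)CC)C[C@@H](O[Si](CC)(CC)CC)[C@@H](C)[C@H](O[Si](CC)(CC)CC)/C=C\C[C@H](O[Si](C)(C)C(C)(C)C)CCC[C@H](O[Si](C)(C)C(C)(C)C)CCC[C@H](O[Si](C)(C)C(C)(C)C)CCCCCC/C=C\C[C@@H]([C@@H](C)[C@H](OCc2ccc(OC)cc2)CCCCC[C@@H](C)O[Si](C)(C)C(C)(C)C)OC(=O)\C=C\1 | intermediate
77 | 43-hydroxy macrolactone (hepta-TES, tetra-TBS) | CC1=C/C[C@H](O[Si](CC)(CC)CC)C[C@@H](O[Si](CC)(CC)CC)C[C@H](O[Si](CC)(CC)CC)C[C@@H](O[Si](CC)(CC)CC)C[C@H](O[Si](CC)(CC)CC)C[C@@H](O[Si](CC)(CC)CC)[C@@H](C)[C@H](O[Si](CC)(CC)CC)/C=C\C[C@H](O[Si](C)(C)C(C)(C)C)CCC[C@H](O[Si](C)(C)C(C)(C)C)CCC[C@H](O[Si](C)(C)C(C)(C)C)CCCCCC/C=C\C[C@@H]([C@@H](C)[C@H](O)CCCCC[C@@H](C)O[Si](C)(C)C(C)(C)C)OC(=O)\C=C\1 | intermediate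
78 | CNP0071908.1 | CC1=C/C[C@H](O)C[C@@H](O)C[C@H](O)C[C@@H](O)C[C@H](O)C[C@@H](O)[C@@H](C)[C@H](O)/C=C\C[C@H](O)CCC[C@H](O)CCC[C@H](O)CCCCCC/C=C\C[C@@H]([C@@H](C)[C@H](O)CCCCC[C@@H](C)O)OC(=O)\C=C\1 | target

**Totals**
Total step count: 42 (each one-pot sequence counted once; step 7 is counted once although it is run before each of the four linchpin couplings).
Longest linear sequence: 21 steps (1–5, 10–15, 32–37, 39–42).

**Three steps most likely to fail**

Step 10 (union of 10 with 22). Lithiating the hindered dithiane beside the propargylic alkoxide may be slow or go astray, and the dianion may open the epoxide sluggishly. The fallback sets out from 22 and 8 and comes back at 27; it forms C16–C17 by an aldol instead of a dithiane alkylation. Epoxide 22 is opened with LiEt3BH to the C15 methyl carbinol F1, which is oxidised (SO3·pyridine, DMSO, Et3N) to the methyl ketone F2 and converted (LiN(i-Pr)2, Me3SiCl, −78 °C) to the trimethylsilyl enol ether F3. Alcohol 8 is protected (4-methoxybenzyl trichloroacetimidate, cat. La(OTf)3) as the PMB ether F4 and ozonised (O3; PPh3) to the aldehyde F5. A chelation-controlled Mukaiyama aldol of F3 with F5 (MgBr2·OEt2, CH2Cl2, −78 °C) gives the β-hydroxy ketone F6, with C17 anti to both the C18 methyl and O19 because both sit on one face of the chelate. Me4NBH(OAc)3 then gives the 15,17-anti diol F7, Bu4NF the desilylated tetrol F8, MeI/CaCO3 the 9,13-dione F9, and a second Me4NBH(OAc)3 reduction the hexol PMB ether F10; DDQ removes the PMB group and returns to 27.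

Step 37 (iodo-olefination of 66). Z/E selectivity and yield are modest on β-silyloxy aldehydes, and excess basic ylide may cause elimination. The fallback sets out from 66 and comes back at 76, building the diene by olefinations and closing the ring at C2=C3. Still–Gennari olefination (ethyl 2-[bis(2,2,2-trifluoroethoxy)phosphoryl]propanoate, KN(SiMe3)2, 18-crown-6, THF, −78 °C) gives the (Z)-2-methyl enoate F11; i-Bu2AlH reduces it to the allylic alcohol F12; MnO2 oxidises only the allylic hydroxyl to the (Z)-enal F13. O41 is then acylated with diethylphosphonoacetic acid (DCC, DMAP) to the phosphonoacetate F14, and an intramolecular Horner–Wadsworth–Emmons reaction under Masamune–Roush conditions (LiCl, i-Pr2NEt, MeCN, high dilution) forms the (2E)-alkene and returns to 76.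

Step 40 (Stille macrocyclisation). Closing a 42-membered ring may lose out to oligomerisation and protodestannylation. The fallback sets out from 71 and 74 and comes back at 76, closing the ring at the ester instead. Intermolecular Stille coupling of 71 with 74 (Pd2(dba)3, AsPh3, DMF, rt) gives the (2E,4Z)-dienoic seco acid F15; Yamaguchi macrolactonisation (2,4,6-trichlorobenzoyl chloride, Et3N, THF; then DMAP, toluene, high dilution) onto the only free hydroxyl (O41) returns to 76.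

Further compounds
F1 | step 10 | C4′–C16 15-carbinol (C16 methyl; 7,11-bis-OTBS; dithianes at C9, C13) | C=CC[C@H](O[Si](C)(C)C(C)(C)C)CC1(SCCCS1)C[C@H](O[Si](C)(C)C(C)(C)C)CC2(SCCCS2)C[C@@H](C)O
F2 | step 10 | C4′–C16 methyl ketone (C15 ketone) | C=CC[C@H](O[Si](C)(C)C(C)(C)C)CC1(SCCCS1)C[C@H](O[Si](C)(C)C(C)(C)C)CC2(SCCCS2)CC(C)=O
F3 | step 10 | trimethylsilyl enol ether of F2 | C=CC[C@H](O[Si](C)(C)C(C)(C)C)CC1(SCCCS1)C[C@H](O[Si](C)(C)C(C)(C)C)CC2(SCCCS2)CC(=C)O[Si](C)(C)C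
F4 | step 10 | PMB ether of 8 | C/C=C/[C@@H](C)[C@H](OCc1ccc(OC)cc1)C#C[Si](C)(C)C
F5 | step 10 | C17 aldehyde (18-Me, 19-OPMB, 21-TMS) | O=C[C@@H](C)[C@H](OCc1ccc(OC)cc1)C#C[Si](C)(C)C
F6 | step 10 | aldol adduct (C15 ketone, 17-OH, 19-OPMB) | C=CC[C@H](O[Si](C)(C)C(C)(C)C)CC1(SCCCS1)C[C@H](O[Si](C)(C)C(C)(C)C)CC2(SCCCS2)CC(=O)C[C@@H](O)[C@@H](C)[C@H](OCc3ccc(OC)cc3)C#C[Si](C)(C)C
F7 | step 10 | 15,17-anti diol (7,11-bis-OTBS; dithianes at C9, C13; 19-OPMB; 21-TMS) | C=CC[C@H](O[Si](C)(C)C(C)(C)C)CC1(SCCCS1)C[C@H](O[Si](C)(C)C(C)(C)C)CC2(SCCCS2)C[C@H](O)C[C@@H](O)[C@@H](C)[C@H](OCc3ccc(OC)cc3)C#C[Si](C)(C)C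
F8 | step 10 | desilylated tetrol (dithianes at C9, C13; 19-OPMB; terminal alkyne) | C=CC[C@H](O)CC1(SCCCS1)C[C@H](O)CC2(SCCCS2)C[C@H](O)C[C@@H](O)[C@@H](C)[C@H](OCc3ccc(OC)cc3)C#C
F9 | step 10 | 9,13-dione (7,11,15,17-tetrol; 19-OPMB) | C=CC[C@H](O)CC(=O)C[C@H](O)CC(=O)C[C@H](O)C[C@@H](O)[C@@H](C)[C@H](OCc1ccc(OC)cc1)C#C
F10 | step 10 | hexol 19-PMB ether | C=CC[C@H](O)C[C@@H](O)C[C@H](O)C[C@@H](O)C[C@H](O)C[C@@H](O)[C@@H](C)[C@H](OCc1ccc(OC)cc1)C#C
F11 | step 37 | ethyl (Z)-2-methyl enoate (C3 ester, 4Z; 41-OH) | C/C(C(=O)OCC)=C/C[C@H](O[Si](CC)(CC)CC)C[C@@H](O[Si](CC)(CC)CC)C[C@H](O[Si](CC)(CC)CC)C[C@@H](O[Si](CC)(CC)CC)C[C@H](O[Si](CC)(CC)CC)C[C@@H](O[Si](CC)(CC)CC)[C@@H](C)[C@H](O[Si](CC)(CC)CC)/C=C\C[C@H](O[Si](C)(C)C(C)(C)C)CCC[C@H](O[Si](C)(C)C(C)(C)C)CCC[C@H](O[Si](C)(C)C(C)(C)C)CCCCCC/C=C\C[C@H](O)[C@@H](C)[C@H](OCc1ccc(OC)cc1)CCCCC[C@@H](C)O[Si](C)(C)C(C)(C)C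
F12 | step 37 | (Z)-allylic alcohol (C3–OH; 41-OH) | C/C(CO)=C/C[C@H](O[Si](CC)(CC)CC)C[C@@H](O[Si](CC)(CC)CC)C[C@H](O[Si](CC)(CC)CC)C[C@@H](O[Si](CC)(CC)CC)C[C@H](O[Si](CC)(CC)CC)C[C@@H](O[Si](CC)(CC)CC)[C@@H](C)[C@H](O[Si](CC)(CC)CC)/C=C\C[C@H](O[Si](C)(C)C(C)(C)C)CCC[C@H](O[Si](C)(C)C(C)(C)C)CCC[C@H](O[Si](C)(C)C(C)(C)C)CCCCCC/C=C\C[C@H](O)[C@@H](C)[C@H](OCc1ccc(OC)cc1)CCCCC[C@@H](C)O[Si](C)(C)C(C)(C)C
F13 | step 37 | (Z)-enal (C3 aldehyde; 41-OH) | C/C(C=O)=C/C[C@H](O[Si](CC)(CC)CC)C[C@@H](O[Si](CC)(CC)CC)C[C@H](O[Si](CC)(CC)CC)C[C@@H](O[Si](CC)(CC)CC)C[C@H](O[Si](CC)(CC)CC)C[C@@H](O[Si](CC)(CC)CC)[C@@H](C)[C@H](O[Si](CC)(CC)CC)/C=C\C[C@H](O[Si](C)(C)C(C)(C)C)CCC[C@H](O[Si](C)(C)C(C)(C)C)CCC[C@H](O[Si](C)(C)C(C)(C)C)CCCCCC/C=C\C[C@H](O)[C@@H](C)[C@H](OCc1ccc(OC)cc1)CCCCC[C@@H](C)O[Si](C)(C)C(C)(C)C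
F14 | step 37 | 41-O-(diethylphosphonoacetyl) ester of F13 | C/C(C=O)=C/C[C@H](O[Si](CC)(CC)CC)C[C@@H](O[Si](CC)(CC)CC)C[C@H](O[Si](CC)(CC)CC)C[C@@H](O[Si](CC)(CC)CC)C[C@H](O[Si](CC)(CC)CC)C[C@@H](O[Si](CC)(CC)CC)[C@@H](C)[C@H](O[Si](CC)(CC)CC)/C=C\C[C@H](O[Si](C)(C)C(C)(C)C)CCC[C@H](O[Si](C)(C)C(C)(C)C)CCC[C@H](O[Si](C)(C)C(C)(C)C)CCCCCC/C=C\C[C@H](OC(=O)CP(=O)(OCC)OCC)[C@@H](C)[C@H](OCc1ccc(OC)cc1)CCCCC[C@@H](C)O[Si](C)(C)C(C)(C)C
F15 | step 40 | (2E,4Z,20Z,38Z)-seco acid (C1 acid; 41-OH) | OC(=O)/C=C/C(C)=C\C[C@H](O[Si](CC)(CC)CC)C[C@@H](O[Si](CC)(CC)CC)C[C@H](O[Si](CC)(CC)CC)C[C@@H](O[Si](CC)(CC)CC)C[C@H](O[Si](CC)(CC)CC)C[C@@H](O[Si](CC)(CC)CC)[C@@H](C)[C@H](O[Si](CC)(CC)CC)/C=C\C[C@H](O[Si](C)(C)C(C)(C)C)CCC[C@H](O[Si](C)(C)C(C)(C)C)CCC[C@H](O[Si](C)(C)C(C)(C)C)CCCCCC/C=C\C[C@H](O)[C@@H](C)[C@H](OCc1ccc(OC)cc1)CCCCC[C@@H](C)O[Si](C)(C)C(C)(C)C
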